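**Plan**
Retrosynthesis: the C23 acetate and the C30 ketone are adjusted last. Ring A is cut at C5–C16 (vinylogous aldol condensation) and at C16–O (enolate oxygenation), ring C at C7–C15 (enolate addition–elimination), and ring B with C13 is removed as cyclohexane-1,3-dione plus formaldehyde (hetero-Diels–Alder at the C11=C12 enamide).
The nine-membered ring E is cut at C22–C28 by an oxy-Cope transform that restores the C11–C30 bond of a 2-alkenyl-3-vinylpyrrolidin-3-ol fused to ring D. Ring D is opened at C12=C22 (metathesis) and the pyrrolidine is traced to (R)-3-amino-2-methylpropanoic acid.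
Forward order: pyrrolidine, ring D, ring E by sigmatropic ring expansion, ring B attached and ring C closed, ring A, then oxidation-state and protecting-group adjustment.
Stereochemistry: C32 comes from the amino acid and directs C30 (vinyl anti to methyl); C30 directs C11 (vinyl anti to silyloxy); C11 is relayed to C22 in the rearrangement. The ring E bridge then fixes C12 and C7, the C22 side shields one face at C16, and the C16 hydroxyl directs hydrogen to C5.

Key step: step 13

Remarks. Atom numbers are the positions of the atoms in the target SMILES read from left to right (C5 ester-bearing carbon, C7 and C22 quaternary carbons, C8 lactam carbonyl, N10, C14=C15 enone, C16 carbinol, C20 enone carbonyl, C23 acetoxymethyl carbon, C30 ketone, C32 methyl-bearing carbon). Rings: A = C5/C6/C7/C15/C16, B = cyclohexenone, C = C7/C15/C14/C13/C12/C22, D = lactam, E = nine-membered ring. Assumption: the configuration of the temporary C30 carbinol (23 to 39) is immaterial because C30 is reoxidised in step 26; one epimer is drawn. Compounds 25 and 28 to 30 are expected as C7 epimers and 34 as an E/Z mixture; both converge later. Diazomethane is generated from N-methyl-N-nitroso-p-toluenesulfonamide.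

Step 1
Reactants: 1 (R)-3-[(tert-butoxycarbonyl)amino]-2-methylpropanoic acid
Product: 3 tert-butyl N-[(2R)-4-diazo-2-methyl-3-oxobutyl]carbamate, via mixed anhydride 2 (not isolated)
Conditions: iBuOCOCl, N-methylmorpholine, THF, −15 °C; then CH2N2, Et2O, 0 °C
Reagents that add atoms: diazomethane, C=[N+]=[N-]
Why: Acylation of diazomethane by the mixed anhydride (first stage of an Arndt–Eistert sequence) gives the α-diazoketone at low temperature, which should leave the C32 stereocenter untouched.

Step 2
Reactants: 3 tert-butyl N-[(2R)-4-diazo-2-methyl-3-oxobutyl]carbamate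
Product: 4 tert-butyl (4R)-4-methyl-3-oxopyrrolidine-1-carboxylate
Conditions: Rh2(OAc)4 (1 mol %), CH2Cl2, 25 °C
Reagents that add atoms: none
Why: Rhodium-carbenoid N–H insertion into the carbamate closes the five-membered ring (N10–C11) under neutral conditions that should not epimerise C32.

Step 3
Reactants: 4 tert-butyl (4R)-4-methyl-3-oxopyrrolidine-1-carboxylate; 5 vinylmagnesium bromide
Product: 6 tert-butyl (3R,4R)-3-ethenyl-3-hydroxy-4-methylpyrrolidine-1-carboxylate
Conditions: CeCl3, THF, −78 °C
Reagents that add atoms: none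
Why: 1,2-Addition of the weakly basic vinylcerium reagent should occur anti to the adjacent C32 methyl group, setting C30 with vinyl trans and hydroxyl cis to methyl while suppressing enolisation.

Step 4
Reactants: 6 tert-butyl (3R,4R)-3-ethenyl-3-hydroxy-4-methylpyrrolidine-1-carboxylate
Product: 8 (3R,4R)-3-ethenyl-4-methyl-3-(triethylsilyloxy)pyrrolidine, via silyl carbamate 7 (not isolated)
Conditions: Et3SiOTf (3 equiv), 2,6-lutidine, CH2Cl2, 0 → 25 °C; then MeOH
Reagents that add atoms: triethylsilyl trifluoromethanesulfonate, CC[Si](CC)(CC)OS(=O)(=O)C(F)(F)F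
Why: The silyl triflate silylates the tertiary alcohol and converts the tert-butyl carbamate into a silyl carbamate that loses CO2 on methanolysis (silyl-triflate carbamate cleavage), giving the free amine with the carbinol masked.

Step 5
Reactants: 8 (3R,4R)-3-ethenyl-4-methyl-3-(triethylsilyloxy)pyrrolidine
Product: 10 cyclic nitrone 4-ethenyl-3-methyl-4-(triethylsilyloxy)-3,4-dihydro-2H-pyrrole 1-oxide (C=N at C11), via N-hydroxypyrrolidine 9 (not isolated)
Conditions: Na2WO4·2H2O (5 mol %), urea·H2O2, MeOH, 0 → 25 °C
Reagents that add atoms: hydrogen peroxide (as its urea adduct), OO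
Why: Tungstate-catalysed peroxide oxidation of the secondary amine through the hydroxylamine gives the nitrone, and C=N should form at C11 because the C–H bond anti to the C30–O bond is lost preferentially, as is known for 3-alkoxypyrrolidines.

Step 6
Reactants: 10 cyclic nitrone; 5 vinylmagnesium bromide
Product: 11 2,3-diethenyl-1-hydroxy-4-methyl-3-(triethylsilyloxy)pyrrolidine (vinyl groups cis; C11 vinyl trans to the silyloxy group)
Conditions: THF, −78 → 0 °C
Reagents that add atoms: none
Why: Grignard addition to the cyclic nitrone should take place anti to the neighbouring silyloxy group (the usual trans selectivity of 3-alkoxy-1-pyrroline N-oxides), so the new C11 vinyl group is cis to the C30 vinyl group.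

Step 7
Reactants: 11 N-hydroxy divinylpyrrolidine
Product: 12 2,3-diethenyl-4-methyl-3-(triethylsilyloxy)pyrrolidine (same relative configuration)
Conditions: Zn, AcOH, EtOH, 25 °C
Reagents that add atoms: none
Why: Dissolving-metal reduction with zinc cleaves the N–O bond of the hydroxylamine without affecting the alkenes or the silyl ether.

Step 8
Reactants: 12 divinylpyrrolidine; 13 itaconic anhydride
Product: 14 2-methylidene-4-oxo-4-(pyrrolidin-1-yl)butanoic acid derived from 12
Conditions: CH2Cl2, 0 → 25 °C
Reagents that add atoms: none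
Why: Aminolysis of the cyclic anhydride occurs at the non-conjugated carbonyl remote from the methylidene group, giving the N-acylpyrrolidine (C8, C7, C22, C23) with a free acrylic acid.

Step 9
Reactants: 14 amido acid
Product: 16 N-[3-(hydroxymethyl)but-3-enoyl] derivative of 12, via mixed anhydride 15 (not isolated)
Conditions: iBuOCOCl, N-methylmorpholine, THF, −15 °C; then NaBH4, H2O, 0 °C
Reagents that add atoms: none
Why: Mixed-anhydride activation followed by borohydride reduction converts the carboxylic acid into the allylic alcohol chemoselectively beside the tertiary amide.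

Step 10
Reactants: 16 allylic alcohol
Product: 17 N-{3-[(tert-butyldiphenylsilyloxy)methyl]but-3-enoyl} derivative of 12
Conditions: tBuPh2SiCl, imidazole, DMF, 25 °C
Reagents that add atoms: tert-butyl(chloro)diphenylsilane, CC(C)(C)[Si](Cl)(c1ccccc1)c1ccccc1
Why: Silylation of the primary alcohol gives a robust C23 ether that should survive the later basic and acidic steps.

Step 11
Reactants: 17 triene amide
Product: 18 1-ethenyl-2-methyl-1-(triethylsilyloxy)-7-[(tert-butyldiphenylsilyloxy)methyl]-2,3,6,8a-tetrahydroindolizin-5(1H)-one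
Conditions: second-generation Grubbs catalyst RuCl2(=CHPh)(H2IMes)(PCy3) (5 mol %), CH2Cl2, 40 °C
Reagents that add atoms: none
Why: Ring-closing metathesis joins the C11 vinyl group and the 1,1-disubstituted acyl alkene into six-membered ring D (C12=C22), while the vinyl group on the fully substituted silyloxy-bearing C30 should be too hindered to engage.

Step 12
Reactants: 18 bicyclic lactam silyl ether
Product: 19 1-ethenyl-1-hydroxy-2-methyl-7-[(tert-butyldiphenylsilyloxy)methyl]-2,3,6,8a-tetrahydroindolizin-5(1H)-one
Conditions: HF·pyridine, pyridine, THF, 0 °C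
Reagents that add atoms: none
Why: Buffered fluoride removes the labile triethylsilyl ether selectively (silyl ether cleavage) and leaves the tert-butyldiphenylsilyl ether.

Step 13
Reactants: 19 bicyclic lactam carbinol
Product: 22 bridged keto enamide 7-[(tert-butyldiphenylsilyloxy)methyl]-3-methyl-1-azabicyclo[5.2.2]undec-8-ene-4,11-dione, via potassium alkoxide 20 (not isolated), via potassium enolate 21 (not isolated)
Conditions: KN(SiMe3)2 (1.1 equiv), 18-crown-6, THF, −78 → 0 °C; then AcOH, −78 °C
Reagents that add atoms: none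
Why: The base deprotonates the tertiary carbinol, and the potassium alkoxide 20, freed from ion pairing by the crown ether, undergoes a [3,3]-sigmatropic shift through a boat-like transition state in which C28 bonds to C22 while C11–C30 breaks, giving enolate 21 and the N10–C11=C12 enamide. The closest known reaction type is the anionic oxy-Cope ring expansion of cis-1,2-dialkenylcyclopentanols to cyclononenones with potassium bases and 18-crown-6. Ring E closes by four-atom ring expansion of the pyrrolidine, not by end-to-end cyclisation, and so bridges N10 and C22 of ring D. The new quaternary stereocenter C22 is controlled by C11 through suprafacial transfer, because C28 must add to the ring D face from which C30 departs, which the cis relation of the C30 vinyl group and C12 (steps 3 and 6) enforces. The step needs O–H deprotonation in preference to C7–H and rearrangement faster than drift of the C12=C22 bond into conjugation; stoichiometric base at low temperature, the nitrogen donor on C11 that weakens the breaking bond, and a cold acetic acid quench that also protects C32 next to the new ketone are meant to secure this.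

Step 14
Reactants: 22 bridged keto enamide
Product: 23 4-hydroxy-7-[(tert-butyldiphenylsilyloxy)methyl]-3-methyl-1-azabicyclo[5.2.2]undec-8-en-11-one
Conditions: NaBH4, MeOH, 0 °C
Reagents that add atoms: none
Why: Borohydride reduction turns the ketone into a carbinol so that C32 cannot epimerise and no ketone enolate or transannular reaction with the enamide interferes later.

Step 15
Reactants: 23 bridged hydroxy enamide
Product: 24 C30 tert-butyldimethylsilyl ether of 23
Conditions: tBuMe2SiOTf, 2,6-lutidine, CH2Cl2, 0 °C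
Reagents that add atoms: tert-butyldimethylsilyl trifluoromethanesulfonate, CC(C)(C)[Si](C)(C)OS(=O)(=O)C(F)(F)F
Why: Silyl triflate silylation protects the hindered secondary alcohol under non-acidic conditions that the enamide tolerates.

Step 16
Reactants: 24 silyl ether
Product: 25 S-ethyl thioester at C7 of 24
Conditions: LiN(iPr)2, THF, −78 °C; then EtSC(O)Cl
Reagents that add atoms: S-ethyl chlorothioformate, CCSC(Cl)=O
Why: Claisen-type C-acylation of the lithium lactam enolate installs the carbon that becomes C6 and makes C7–H acidic enough for a later soft-enolate cyclisation.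

Step 17
Reactants: 25 thioester; 26 cyclohexane-1,3-dione
Product: 28 hetero-Diels–Alder adduct (dihydropyran N,O-acetal across C11–C12 fused to the cyclohexenone), via methylidene dione 27 (not isolated)
Conditions: aq. CH2O, L-proline (cat.), MeCN, 25 °C
Reagents that add atoms: formaldehyde, C=O
Why: In this domino Knoevenagel–hetero-Diels–Alder reaction the 2-methylidene-1,3-dione adds as an electron-poor 1-oxadiene to the enamide with C13 bonding to C12 from the face opposite the ring E bridge, which sets C12 (and the transient C11 center) cis.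

Step 18
Reactants: 28 hetero-Diels–Alder adduct
Product: 29 2-substituted cyclohexane-1,3-dione with C11 as methylene
Conditions: Et3SiH, BF3·OEt2, CH2Cl2, −78 → −30 °C
Reagents that add atoms: none
Why: Lewis acid ionisation of the N,O-acetal gives the N-acyliminium ion, which the silane reduces (ionic hydrogenation) while the dione is released.

Step 19
Reactants: 29 dione
Product: 30 3-chloro-2-substituted cyclohex-2-en-1-one
Conditions: (COCl)2, DMF (cat.), CH2Cl2, 0 °C
Reagents that add atoms: oxalyl chloride, ClC(=O)C(Cl)=O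
Why: Oxalyl chloride converts the vinylogous acid into the vinylogous acid chloride, the electrophile for ring C closure.

Step 20
Reactants: 30 chloro enone
Product: 31 tetracyclic thioester (rings B to E; C7 quaternary)
Conditions: Cs2CO3, MeCN, 40 °C
Reagents that add atoms: none
Why: Intramolecular conjugate addition–elimination of the soft thioester-amide enolate at C15 closes ring C; only the C7 configuration that places C15 on the side of C13 can cyclise, and both C7 epimers converge through the planar enolate.

Step 21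
Reactants: 31 tetracyclic thioester
Product: 32 tetracyclic C7 aldehyde
Conditions: Et3SiH, Pd/C (10 %), acetone, 25 °C
Reagents that add atoms: none
Why: Fukuyama thioester reduction gives the aldehyde without reducing the tetrasubstituted enone or the lactam.

Step 22
Reactants: 32 aldehyde; 33 methyl 2-(dimethoxyphosphoryl)-2-methoxyacetate
Product: 34 methyl 2-methoxyacrylate attached through C6 to C7
Conditions: LiN(SiMe3)2, THF, −78 → 0 °C
Reagents that add atoms: none
Why: Horner–Wadsworth–Emmons olefination with the preformed phosphonate anion gives a masked α-keto ester, the anion being too weak a base to enolise the enone.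

Step 23
Reactants: 34 enol ether
Product: 36 pentacyclic dienone ester (ring A closed with C5=C16; free C30 hydroxyl), via keto ester 35 (not isolated)
Conditions: 2 M aq. HCl, THF, 25 °C; then DBU, toluene, 60 °C
Reagents that add atoms: none
Why: Acid hydrolysis of the enol ether (and of the C30 silyl ether) unmasks the α-keto ester, whose electrophilic ketone then undergoes an intramolecular vinylogous aldol condensation with the γ-methylene C16 of the enone.

Step 24
Reactants: 36 dienone ester
Product: 38 C16 carbinol with C5=C6 enoate, via hydroperoxide 37 (not isolated)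
Conditions: KOtBu, O2, P(OEt)3, THF/tBuOH, −40 °C; then AcOH
Reagents that add atoms: dioxygen, O=O
Why: Autoxidation of the extended enolate formed by deprotonation at C6 should capture oxygen at the γ-carbon C16 with shift of the ring A double bond to C5=C6, on the face away from the C22 substituents, and the phosphite reduces the hydroperoxide.

Step 25
Reactants: 38 hydroxy enoate
Product: 39 saturated β-hydroxy ester (C5–H cis to the C16 hydroxyl)
Conditions: H2 (1 atm), [Ir(cod)(PCy3)(py)]PF6 (5 mol %), CH2Cl2, 25 °C
Reagents that add atoms: none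
Why: In this hydroxyl-directed hydrogenation the cationic iridium catalyst bound to the C16 hydroxyl delivers hydrogen to the same face of the trisubstituted C5=C6 alkene, setting C5, while the tetrasubstituted enone should remain.

Step 26
Reactants: 39 diol ester
Product: 40 C30 ketone with C23 silyl ether
Conditions: Dess–Martin periodinane, NaHCO3, CH2Cl2, 25 °C
Reagents that add atoms: none
Why: Dess–Martin oxidation of the secondary C30 carbinol restores the ketone, and the tertiary C16 alcohol cannot be oxidised.

Step 27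
Reactants: 40 silyl ether
Product: 41 C23 primary alcohol (deacetyl target)
Conditions: HF·pyridine, THF, 25 °C
Reagents that add atoms: none
Why: Fluoride-mediated silyl ether cleavage frees the primary alcohol under conditions mild enough for the β-hydroxy ester and the ketone.

Step 28
Reactants: 41 primary alcohol
Product: 42 CNP0211170.1
Conditions: Ac2O, pyridine, DMAP (cat.), CH2Cl2, 0 °C
Reagents that add atoms: acetic anhydride, CC(=O)OC(C)=O
Why: Acetylation of the primary alcohol completes the target, and the tertiary C16 hydroxyl should not react under these mild conditions.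

**Compound list**
1 | (R)-3-[(tert-butoxycarbonyl)amino]-2-methylpropanoic acid | CC(C)(C)OC(=O)NC[C@@H](C)C(O)=O | starting material
2 | isobutyl carbonic mixed anhydride of 1 | CC(C)(C)OC(=O)NC[C@@H](C)C(=O)OC(=O)OCC(C)C | intermediate (not isolated)
3 | tert-butyl N-[(2R)-4-diazo-2-methyl-3-oxobutyl]carbamate | CC(C)(C)OC(=O)NC[C@@H](C)C(=O)C=[N+]=[N-] | intermediate
4 | tert-butyl (4R)-4-methyl-3-oxopyrrolidine-1-carboxylate | CC(C)(C)OC(=O)N1C[C@@H](C)C(=O)C1 | intermediate
5 | vinylmagnesium bromide | C=C[Mg]Br | starting material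
6 | tert-butyl (3R,4R)-3-ethenyl-3-hydroxy-4-methylpyrrolidine-1-carboxylate | CC(C)(C)OC(=O)N1C[C@@H](C)[C@](O)(C=C)C1 | intermediate
7 | triethylsilyl 3-ethenyl-4-methyl-3-(triethylsilyloxy)pyrrolidine-1-carboxylate | CC[Si](CC)(CC)OC(=O)N1C[C@@H](C)[C@](O[Si](CC)(CC)CC)(C=C)C1 | intermediate (not isolated)
8 | (3R,4R)-3-ethenyl-4-methyl-3-(triethylsilyloxy)pyrrolidine | N1C[C@@H](C)[C@](O[Si](CC)(CC)CC)(C=C)C1 | intermediate
9 | 1-hydroxy derivative of 8 | ON1C[C@@H](C)[C@](O[Si](CC)(CC)CC)(C=C)C1 | intermediate (not isolated)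
10 | 4-ethenyl-3-methyl-4-(triethylsilyloxy)-3,4-dihydro-2H-pyrrole 1-oxide | [O-][N+]1C[C@@H](C)[C@](O[Si](CC)(CC)CC)(C=C)C=1 | intermediate
11 | 2,3-diethenyl-1-hydroxy-4-methyl-3-(triethylsilyloxy)pyrrolidine, vinyl groups cis | ON1C[C@@H](C)[C@](O[Si](CC)(CC)CC)(C=C)[C@@H]1C=C | intermediate
12 | 2,3-diethenyl-4-methyl-3-(triethylsilyloxy)pyrrolidine, vinyl groups cis | N1C[C@@H](C)[C@](O[Si](CC)(CC)CC)(C=C)[C@@H]1C=C | intermediate
13 | itaconic anhydride (3-methylideneoxolane-2,5-dione) | C=C1CC(=O)OC1=O | starting material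
14 | 2-methylidene-4-oxo-4-(pyrrolidin-1-yl)butanoic acid derived from 12 | OC(=O)C(=C)CC(=O)N1C[C@@H](C)[C@](O[Si](CC)(CC)CC)(C=C)[C@@H]1C=C | intermediate
15 | isobutyl carbonic mixed anhydride of 14 | CC(C)COC(=O)OC(=O)C(=C)CC(=O)N1C[C@@H](C)[C@](O[Si](CC)(CC)CC)(C=C)[C@@H]1C=C | intermediate (not isolated)
16 | N-[3-(hydroxymethyl)but-3-enoyl] derivative of 12 | OCC(=C)CC(=O)N1C[C@@H](C)[C@](O[Si](CC)(CC)CC)(C=C)[C@@H]1C=C | intermediate
17 | N-{3-[(tert-butyldiphenylsilyloxy)methyl]but-3-enoyl} derivative of 12 | C=C(CO[Si](c1ccccc1)(c1ccccc1)C(C)(C)C)CC(=O)N2C[C@@H](C)[C@](O[Si](CC)(CC)CC)(C=C)[C@@H]2C=C | intermediate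
18 | 1-ethenyl-2-methyl-1-(triethylsilyloxy)-7-[(tert-butyldiphenylsilyloxy)methyl]-2,3,6,8a-tetrahydroindolizin-5(1H)-one | O=C1CC(CO[Si](c2ccccc2)(c2ccccc2)C(C)(C)C)=C[C@@H]3N1C[C@@H](C)[C@]3(O[Si](CC)(CC)CC)C=C | intermediate
19 | 1-ethenyl-1-hydroxy-2-methyl-7-[(tert-butyldiphenylsilyloxy)methyl]-2,3,6,8a-tetrahydroindolizin-5(1H)-one | O=C1CC(CO[Si](c2ccccc2)(c2ccccc2)C(C)(C)C)=C[C@@H]3N1C[C@@H](C)[C@]3(O)C=C | intermediate
20 | potassium alkoxide of 19 | O=C1CC(CO[Si](c2ccccc2)(c2ccccc2)C(C)(C)C)=C[C@@H]3N1C[C@@H](C)[C@]3([O-])C=C.[K+] | intermediate (not isolated)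
21 | potassium C29=C30 enolate of 22 | O=C1C[C@]2(CO[Si](c3ccccc3)(c3ccccc3)C(C)(C)C)C=CN1C[C@@H](C)C([O-])=CC2.[K+] | intermediate (not isolated)
22 | 7-[(tert-butyldiphenylsilyloxy)methyl]-3-methyl-1-azabicyclo[5.2.2]undec-8-ene-4,11-dione | O=C1C[C@]2(CO[Si](c3ccccc3)(c3ccccc3)C(C)(C)C)C=CN1C[C@@H](C)C(=O)CC2 | intermediate
23 | 4-hydroxy analogue of 22 (C30 carbinol) | O=C1C[C@]2(CO[Si](c3ccccc3)(c3ccccc3)C(C)(C)C)C=CN1C[C@@H](C)[C@@H](O)CC2 | intermediate
24 | C30 tert-butyldimethylsilyl ether of 23 | O=C1C[C@]2(CO[Si](c3ccccc3)(c3ccccc3)C(C)(C)C)C=CN1C[C@@H](C)[C@@H](O[Si](C)(C)C(C)(C)C)CC2 | intermediate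
25 | C7 S-ethyl thioester of 24 (C7 epimers) | O=C1C(C(=O)SCC)[C@]2(CO[Si](c3ccccc3)(c3ccccc3)C(C)(C)C)C=CN1C[C@@H](C)[C@@H](O[Si](C)(C)C(C)(C)C)CC2 | intermediate
26 | cyclohexane-1,3-dione | O=C1CCCC(=O)C1 | starting material
27 | 2-methylidenecyclohexane-1,3-dione | C=C1C(=O)CCCC1=O | intermediate (not isolated)
28 | hetero-Diels–Alder adduct, dihydropyran N,O-acetal across C11–C12 | O=C1C(C(=O)SCC)[C@]2(CO[Si](c5ccccc5)(c5ccccc5)C(C)(C)C)[C@@H]3CC4=C(CCCC4=O)O[C@@H]3N1C[C@@H](C)[C@@H](O[Si](C)(C)C(C)(C)C)CC2 | intermediate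
29 | 2-substituted cyclohexane-1,3-dione, C11 methylene | O=C1C(C(=O)SCC)[C@]2(CO[Si](c5ccccc5)(c5ccccc5)C(C)(C)C)[C@H](CC3C(=O)CCCC3=O)CN1C[C@@H](C)[C@@H](O[Si](C)(C)C(C)(C)C)CC2 | intermediate
30 | 3-chloro-2-substituted cyclohex-2-en-1-one | O=C1C(C(=O)SCC)[C@]2(CO[Si](c5ccccc5)(c5ccccc5)C(C)(C)C)[C@H](CC3=C(Cl)CCCC3=O)CN1C[C@@H](C)[C@@H](O[Si](C)(C)C(C)(C)C)CC2 | intermediate
31 | tetracyclic C7 thioester, rings B to E | CCSC(=O)[C@@]23C(=O)N4C[C@@H](CC5=C2CCCC5=O)[C@]3(CO[Si](c6ccccc6)(c6ccccc6)C(C)(C)C)CC[C@H](O[Si](C)(C)C(C)(C)C)[C@H](C)C4 | intermediate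
32 | tetracyclic C7 aldehyde | O=C[C@@]23C(=O)N4C[C@@H](CC5=C2CCCC5=O)[C@]3(CO[Si](c6ccccc6)(c6ccccc6)C(C)(C)C)CC[C@H](O[Si](C)(C)C(C)(C)C)[C@H](C)C4 | intermediate
33 | methyl 2-(dimethoxyphosphoryl)-2-methoxyacetate | COC(=O)C(OC)P(=O)(OC)OC | starting material
34 | methyl 2-methoxyacrylate on C7 (E/Z mixture) | COC(=O)C(OC)=C[C@@]23C(=O)N4C[C@@H](CC5=C2CCCC5=O)[C@]3(CO[Si](c6ccccc6)(c6ccccc6)C(C)(C)C)CC[C@H](O[Si](C)(C)C(C)(C)C)[C@H](C)C4 | intermediate
35 | α-keto ester with free C30 hydroxyl | COC(=O)C(=O)C[C@@]23C(=O)N4C[C@@H](CC5=C2CCCC5=O)[C@]3(CO[Si](c6ccccc6)(c6ccccc6)C(C)(C)C)CC[C@H](O)[C@H](C)C4 | intermediate (not isolated)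
36 | pentacyclic dienone ester, C5=C16 | COC(=O)C=1C[C@@]23C(=O)N4C[C@@H](CC5=C2C=1CCC5=O)[C@]3(CO[Si](c6ccccc6)(c6ccccc6)C(C)(C)C)CC[C@H](O)[C@H](C)C4 | intermediate
37 | C16 hydroperoxide, C5=C6 | COC(=O)C1=C[C@@]23C(=O)N4C[C@@H](CC5=C2[C@]1(OO)CCC5=O)[C@]3(CO[Si](c6ccccc6)(c6ccccc6)C(C)(C)C)CC[C@H](O)[C@H](C)C4 | intermediate (not isolated)
38 | C16 carbinol, C5=C6 enoate | COC(=O)C1=C[C@@]23C(=O)N4C[C@@H](CC5=C2[C@]1(O)CCC5=O)[C@]3(CO[Si](c6ccccc6)(c6ccccc6)C(C)(C)C)CC[C@H](O)[C@H](C)C4 | intermediate
39 | saturated β-hydroxy ester, C30 carbinol | COC(=O)[C@@H]1C[C@@]23C(=O)N4C[C@@H](CC5=C2[C@]1(O)CCC5=O)[C@]3(CO[Si](c6ccccc6)(c6ccccc6)C(C)(C)C)CC[C@H](O)[C@H](C)C4 | intermediate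
40 | C30 ketone, C23 silyl ether | COC(=O)[C@@H]1C[C@@]23C(=O)N4C[C@@H](CC5=C2[C@]1(O)CCC5=O)[C@]3(CO[Si](c6ccccc6)(c6ccccc6)C(C)(C)C)CCC(=O)[C@H](C)C4 | intermediate
41 | C23 primary alcohol (deacetyl target) | COC(=O)[C@@H]1C[C@@]23C(=O)N4C[C@@H](CC5=C2[C@]1(O)CCC5=O)[C@]3(CO)CCC(=O)[C@H](C)C4 | intermediate
42 | CNP0211170.1 | COC(=O)[C@@H]1C[C@@]23C(=O)N4C[C@@H](CC5=C2[C@]1(O)CCC5=O)[C@]3(COC(C)=O)CCC(=O)[C@H](C)C4 | target

**Totals**
Total step count: 28. Longest linear sequence: 28 steps (1 to 42); the other numbered starting materials are commercial and enter directly.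

**Steps most likely to fail**
Step 13. Proton transfer from C7 to the alkoxide could move the C12=C22 double bond into conjugation with the lactam, or the alkoxide could cleave the C11–C30 bond heterolytically without recombination at C22. Fallback from 19: run the same rearrangement without base. Silylation of 19 (Me3SiCl, imidazole) would give the trimethylsilyl ether F1; heating F1 in o-dichlorobenzene at about 180 °C should give the ring-expanded trimethylsilyl enol ether F2 by the neutral [3,3] shift; K2CO3 in methanol would then cleave the enol ether and rejoin the route at 22.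

Step 24. Oxygen could be captured at C6 or C14 of the extended enolate, could approach C16 from the face of the C22 substituents, or the base could enolise at C19 instead. Fallback from 36: kinetic protonation of the same enolate (KOtBu, then AcOH at −78 °C) should deconjugate the ketone to the β,γ-unsaturated ketone F3. Epoxidation of its electron-rich C15=C16 alkene with mCPBA on the open face would give the C15–C16 epoxide F4. Et3N would then open the epoxide by β-elimination from C14 and return the route at 38.

Step 17. The cycloaddition on the hindered enamide could be slower than consumption of the methylidene dione by a second molecule of 26 or by the thioester enol. Fallback from 25: alkylation of the enamide carbon C12 with 2-(bromomethyl)-3-chlorocyclohex-2-en-1-one under AgOTf activation would give the N-acyliminium triflate F5. Reduction of F5 in the same flask with Et3SiH would rejoin the route at 30 and skip steps 18 and 19.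

**Further compounds**
F1 | step 13 | trimethylsilyl ether of 19 | O=C1CC(CO[Si](c2ccccc2)(c2ccccc2)C(C)(C)C)=C[C@@H]3N1C[C@@H](C)[C@]3(O[Si](C)(C)C)C=C
F2 | step 13 | ring-expanded trimethylsilyl enol ether of 22 | O=C1C[C@]2(CO[Si](c3ccccc3)(c3ccccc3)C(C)(C)C)C=CN1C[C@@H](C)C(O[Si](C)(C)C)=CC2
F3 | step 24 | β,γ-unsaturated ketone with C14–H, C15=C16 and C5=C6 (C14 epimers) | COC(=O)C1=C[C@@]23C(=O)N4C[C@@H](CC5C2=C1CCC5=O)[C@]3(CO[Si](c6ccccc6)(c6ccccc6)C(C)(C)C)CC[C@H](O)[C@H](C)C4
F4 | step 24 | C15–C16 epoxide of F3 | COC(=O)C1=C[C@@]23C(=O)N4C[C@@H](CC5[C@]2(O6)[C@@]61CCC5=O)[C@]3(CO[Si](c7ccccc7)(c7ccccc7)C(C)(C)C)CC[C@H](O)[C@H](C)C4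
F5 | step 17 | N-acyliminium triflate (C11=N10) carrying the chloro enone on C12 | O=C1C(C(=O)SCC)[C@]2(CO[Si](c5ccccc5)(c5ccccc5)C(C)(C)C)[C@H](CC3=C(Cl)CCCC3=O)C=[N+]1C[C@@H](C)[C@@H](O[Si](C)(C)C(C)(C)C)CC2.[O-]S(=O)(=O)C(F)(F)F
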